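A direct plan would join the symmetric 2-prenyl-5-methoxyresorcinol A1 with the trans-epoxy aldehyde A2, which would be made by amine-catalysed epoxidation of the E-enal.
An arylboronic acid would template ortho-hydroxyalkylation of A1 (C4–C4a) and then 6-endo opening of the aryl epoxide by the phenol (O1–C2), to give the cis-fused 3,4-boronate A3, which transesterification would free.
Its weakest steps would be:
- the templated hydroxyalkylation of A1 with an epoxy aldehyde: this electrophile has no precedent in that reaction, and C4 would rest on a weak Felkin preference that has to be corrected afterwards by acid equilibration;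
- the ring closure by phenol attack on the aryl epoxide: 6-endo attack with clean inversion at C2 would have to win over 5-exo closure and over ionisation of the benzylic C–O bond in warm acid;
- the slow feed of A2 into that step: an enolisable, acid-labile epoxy aldehyde would carry two of the three stereocentres, so its ee and survival would limit the whole route.

**Retrosynthetic overview**
Ring C is cut at C3–C4: the cis-3,4-diol (C3–OH, C4–OH) next to the aryl-bearing C2 is read as the product of an intramolecular pinacol coupling of a dialdehyde, with C4 as the formyl group of a ring-A salicylaldehyde and C3 as an α-aryloxy aldehyde.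
The O1–C2 ether is made first, between two fragments, by Mitsunobu inversion of an (S)-mandelate, the only purchased stereocentre; ring C closes last, and C3 and C4 are relayed from C2 in that one event.
Ring A comes from 5-methoxyresorcinol by ortho-prenylation and formylation; ring B comes with the mandelate.
No epoxide is opened, no benzylic cation at C2 or C4 is needed, and C4 is set kinetically in the ring closure.

Key step: step 8

Assumption: methyl (S)-4-hydroxymandelate is taken as a catalogue compound in enantiopure form. Prenyl = 3-methylbut-2-en-1-yl.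

**Step 1**
Reactants: 1 5-methoxyresorcinol (1.5 equiv); 2 prenol (3-methylbut-2-en-1-ol)
Product: 3 5-methoxy-2-prenylbenzene-1,3-diol
Conditions: acidic Al2O3, ClCH2CH2Cl, reflux
Reagents that add atoms: none
Why: Alumina-templated Friedel–Crafts ortho-allylation brings the surface-bound phenol and the activated allylic alcohol together at the carbon flanked by both OH groups and gives the linear prenyl group; the product is symmetric, so its two free ring positions are equivalent, and no stereocentre is formed.

**Step 2**
Reactants: 3 5-methoxy-2-prenylbenzene-1,3-diol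
Product: 5 2,4-dihydroxy-6-methoxy-3-prenylbenzaldehyde, via aryl iminium chloride 4 (not isolated)
Conditions: POCl3 (1.1 equiv), DMF (3 equiv), MeCN, 0 °C → rt; then aq NaOAc, rt
Reagents that add atoms: N,N-dimethylformamide, CN(C)C=O; water, O
Why: In this Vilsmeier–Haack formylation the chloroiminium ion attacks the only kind of free ring position (ortho to OH and OMe, para to the second OH), the iminium group of 4 blocks a second formylation, and the aprotic electrophile and buffered hydrolysis should spare the prenyl alkene.

**Step 3**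
Reactants: 5 2,4-dihydroxy-6-methoxy-3-prenylbenzaldehyde
Product: 6 2-hydroxy-6-methoxy-3-prenyl-4-(triisopropylsilyloxy)benzaldehyde
Conditions: i-Pr3SiCl (1.05 equiv), imidazole (2.2 equiv), DMF, 0 °C → rt
Reagents that add atoms: triisopropylsilyl chloride, CC(C)[Si](Cl)(C(C)C)C(C)C
Why: Silylation should take the more acidic 4-OH (para to CHO), because the 2-OH is held in a hydrogen bond to the formyl group; the bulky triisopropylsilyl group is chosen because an aryl silyl ether para to a formyl group is otherwise labile.

**Step 4**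
Reactants: 7 methyl (S)-4-hydroxymandelate
Product: 8 methyl (S)-2-[4-(tert-butyldimethylsilyloxy)phenyl]-2-hydroxyacetate
Conditions: t-BuMe2SiCl (1.05 equiv), imidazole (2.2 equiv), DMF, 0 °C
Reagents that add atoms: tert-butyldimethylsilyl chloride, CC(C)(C)[Si](C)(C)Cl
Why: Imidazole-mediated silylation is selective for the phenol over the hindered, less acidic α-hydroxy ester OH, and the stereocentre is not touched.

**Step 5**
Reactants: 6 2-hydroxy-6-methoxy-3-prenyl-4-(triisopropylsilyloxy)benzaldehyde; 8 methyl (S)-2-[4-(tert-butyldimethylsilyloxy)phenyl]-2-hydroxyacetate (1.2 equiv)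
Product: 9 methyl (R)-2-[4-(tert-butyldimethylsilyloxy)phenyl]-2-[2-formyl-3-methoxy-6-prenyl-5-(triisopropylsilyloxy)phenoxy]acetate
Conditions: PPh3 (1.5 equiv), DIAD (1.5 equiv), toluene (0.5 M), 0 °C → rt, sonication
Reagents that add atoms: none
Why: In this Mitsunobu etherification the chelated salicyl OH is acidic enough to protonate the betaine, and its phenoxide displaces the oxyphosphonium group by SN2 with inversion (the ester disfavours ionisation), which turns the S carbinol into the R ether carbon that becomes C2; high concentration and sonication are used for the di-ortho-substituted phenol.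

**Step 6**
Reactants: 9 methyl (R)-2-aryl-2-aryloxyacetate
Product: 10 (R)-2-[4-(tert-butyldimethylsilyloxy)phenyl]-2-[2-(hydroxymethyl)-3-methoxy-6-prenyl-5-(triisopropylsilyloxy)phenoxy]ethan-1-ol
Conditions: i-Bu2AlH (5 equiv), CH2Cl2, −78 → −20 °C; aq KNaC4H4O6
Reagents that add atoms: none
Why: Hydride reduction of the ester and the aryl aldehyde under non-basic conditions at low temperature should leave C2 and both aryl silyl ethers untouched and give a stable 1,6-diol on which the ee can be checked.

**Step 7**
Reactants: 10 (R)-1,6-diol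
Product: 11 (R)-2-[4-(tert-butyldimethylsilyloxy)phenyl]-2-[2-formyl-3-methoxy-6-prenyl-5-(triisopropylsilyloxy)phenoxy]acetaldehyde
Conditions: Dess–Martin periodinane (3 equiv), NaHCO3 (10 equiv), CH2Cl2, 0 °C → rt, 45 min; cold aq Na2S2O3/NaHCO3 wash; dried solution used at once
Reagents that add atoms: none
Why: Dess–Martin oxidation with excess reagent binds both primary alcohols to iodine at once, so that no lactol can form, and the bicarbonate buffer, the absence of an amine base and immediate use should guard the enolisable C2–H; no stereocentre is formed.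

**Step 8**
Reactants: 11 (R)-dialdehyde
Product: 12 (2R,3S,4S)-2-[4-(tert-butyldimethylsilyloxy)phenyl]-5-methoxy-8-prenyl-7-(triisopropylsilyloxy)chromane-3,4-diol (2,3-trans, 3,4-cis)
Conditions: SmI2 (0.1 M in THF, 3 equiv), t-BuOH (2 equiv), THF, −78 °C (slow addition of 11) → −30 °C; aq NaHCO3/KNaC4H4O6
Reagents that add atoms: none
Why: SmI2 gives an electron to the conjugated ring-A aldehyde (C4), and the samarium ketyl adds 6-exo-trig to the samarium-bound aliphatic aldehyde carbon (C3) before a second electron is taken up, so that ring C closes through the C3–C4 bond as a samarium diolate. The closest known reaction type is the SmI2 pinacol cyclisation of 1,6-dialdehydes with an α-oxygenated stereocentre, which gives cis-cyclohexane-1,2-diols with the new oxygen anti to the α-substituent. C3 and C4 are set together and relayed from C2: both oxygens sit on one trivalent samarium in the transition state (3,4-cis), the aryl group at C2 lies pseudo-equatorial and puts the C3 oxygen trans to it (3S), and the C4 oxygen goes pseudo-axial, away from the peri 5-OMe group (4S). The step needs electron transfer to the aryl aldehyde to be faster than to the α-aryloxy aldehyde, whose ketyl could expel the ring-A phenoxide, and this should be secured by the lower π* level of the conjugated carbonyl, by −78 °C and by leaving out HMPA. The non-basic medium and the low temperature should keep the C2–H of 11 from enolising before the ring closes.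

**Step 9**
Reactants: 12 bis-silyl flavan-3,4-diol
Product: 13 5-O-methyl-8-prenylafzelechin-4β-ol, (2R,3S,4S)
Conditions: n-Bu4NF (2.5 equiv), AcOH (2.5 equiv), THF, 0 °C → rt, Ar; pH 7 phosphate buffer; Sephadex LH-20
Reagents that add atoms: none
Why: Fluoride cleaves both aryl silyl ethers, with AcOH as buffer so that neither free phenoxide nor acid acts on the acid-labile C4 carbinol or the prenyl group, and the three stereocentres are not involved.

**Compound list**
1 | 5-methoxyresorcinol | COc1cc(O)cc(O)c1 | starting material
2 | prenol (3-methylbut-2-en-1-ol) | CC(C)=CCO | starting material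
3 | 5-methoxy-2-(3-methylbut-2-en-1-yl)benzene-1,3-diol | COc1cc(O)c(CC=C(C)C)c(O)c1 | intermediate
4 | [2,4-dihydroxy-6-methoxy-3-(3-methylbut-2-en-1-yl)benzylidene]dimethylammonium chloride | COc1cc(O)c(CC=C(C)C)c(O)c1C=[N+](C)C.[Cl-] | intermediate
5 | 2,4-dihydroxy-6-methoxy-3-(3-methylbut-2-en-1-yl)benzaldehyde | COc1cc(O)c(CC=C(C)C)c(O)c1C=O | intermediate
6 | 2-hydroxy-6-methoxy-3-(3-methylbut-2-en-1-yl)-4-(triisopropylsilyloxy)benzaldehyde | COc1cc(O[Si](C(C)C)(C(C)C)C(C)C)c(CC=C(C)C)c(O)c1C=O | intermediate
7 | methyl (S)-2-hydroxy-2-(4-hydroxyphenyl)acetate (methyl (S)-4-hydroxymandelate) | COC(=O)[C@@H](O)c1ccc(O)cc1 | starting material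
8 | methyl (S)-2-[4-(tert-butyldimethylsilyloxy)phenyl]-2-hydroxyacetate | COC(=O)[C@@H](O)c1ccc(O[Si](C)(C)C(C)(C)C)cc1 | intermediate
9 | methyl (R)-2-[4-(tert-butyldimethylsilyloxy)phenyl]-2-[2-formyl-3-methoxy-6-(3-methylbut-2-en-1-yl)-5-(triisopropylsilyloxy)phenoxy]acetate | COC(=O)[C@H](Oc1c(C=O)c(OC)cc(O[Si](C(C)C)(C(C)C)C(C)C)c1CC=C(C)C)c1ccc(O[Si](C)(C)C(C)(C)C)cc1 | intermediate
10 | (R)-2-[4-(tert-butyldimethylsilyloxy)phenyl]-2-[2-(hydroxymethyl)-3-methoxy-6-(3-methylbut-2-en-1-yl)-5-(triisopropylsilyloxy)phenoxy]ethan-1-ol | OC[C@H](Oc1c(CO)c(OC)cc(O[Si](C(C)C)(C(C)C)C(C)C)c1CC=C(C)C)c1ccc(O[Si](C)(C)C(C)(C)C)cc1 | intermediate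
11 | (R)-2-[4-(tert-butyldimethylsilyloxy)phenyl]-2-[2-formyl-3-methoxy-6-(3-methylbut-2-en-1-yl)-5-(triisopropylsilyloxy)phenoxy]acetaldehyde | O=C[C@H](Oc1c(C=O)c(OC)cc(O[Si](C(C)C)(C(C)C)C(C)C)c1CC=C(C)C)c1ccc(O[Si](C)(C)C(C)(C)C)cc1 | intermediate
12 | (2R,3S,4S)-2-[4-(tert-butyldimethylsilyloxy)phenyl]-5-methoxy-8-(3-methylbut-2-en-1-yl)-7-(triisopropylsilyloxy)chromane-3,4-diol | COc1cc(O[Si](C(C)C)(C(C)C)C(C)C)c(CC=C(C)C)c2c1[C@H](O)[C@H](O)[C@@H](c1ccc(O[Si](C)(C)C(C)(C)C)cc1)O2 | intermediate
13 | 5-O-methyl-8-prenylafzelechin-4β-ol, (2R,3S,4S) | COc1cc(O)c(CC=C(C)C)c2c1[C@H](O)[C@H](O)[C@@H](c1ccc(O)cc1)O2 | target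

**Step count**
Total steps: 9. Longest linear sequence: 8 (steps 1, 2, 3, 5, 6, 7, 8, 9).

**Steps most likely to fail**

Step 8: the ketyl may add through an open, non-bridged transition state, so that the face of C4 is poorly controlled and a 3,4-trans diol forms beside 12. The fallback replaces kinetic by thermodynamic control at C4 and sets out from 11. The crude diol mixture, which would hold 12 and its C4 epimer (2R,3S,4R)-2-[4-(tert-butyldimethylsilyloxy)phenyl]-5-methoxy-8-prenyl-7-(triisopropylsilyloxy)chromane-3,4-diol F1, would be stirred with PhB(OH)2, 4 Å MS and EtCO2H (20 mol %) in toluene at rt → 40 °C. Only a 3,4-cis diol can close the five-membered dioxaborolane, and the electron-rich benzylic C4–O bond should ionise reversibly under the weak acid, so that F1 drains into the cis-fused (2R,3S,4S)-3,4-O-phenylboronate F2. HN(CH2CH2OH)2 in THF would then free the diol, and the route is rejoined at 12.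

Step 7: the α-aryl-α-aryloxy aldehyde may enolise at C2 during the double oxidation (erosion of ee), or a half-oxidised hydroxy aldehyde may be trapped as a lactol and oxidised on to a lactone. The fallback takes the ester down only to the aldehyde and oxidises only the benzylic alcohol; it sets out from 9. i-Bu2AlH (2.2 equiv) in CH2Cl2 at −78 °C with a cold MeOH/KNaC4H4O6 quench should reduce the aryl aldehyde to the benzylic alcohol and stop the α-aryloxy ester at the aluminium hemiacetal. This would give (R)-2-[4-(tert-butyldimethylsilyloxy)phenyl]-2-[2-(hydroxymethyl)-3-methoxy-6-prenyl-5-(triisopropylsilyloxy)phenoxy]acetaldehyde F3, which should rest as its seven-membered lactol, with the C2–H no longer beside a free carbonyl. Activated MnO2 in CH2Cl2 (neutral, benzylic-selective) would then oxidise the open form, and the route is rejoined at 11.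

Step 5: SN2 attack of the di-ortho-substituted, hydrogen-bonded phenol on the oxyphosphonium salt may be slow, so that ionisation of the 4-silyloxybenzylic centre competes and ee is lost. The fallback uses carbene O–H insertion instead of substitution. Methyl 4-hydroxyphenylacetate would be silylated (t-BuMe2SiCl, imidazole) to methyl 2-[4-(tert-butyldimethylsilyloxy)phenyl]acetate F4, and diazo transfer (4-acetamidobenzenesulfonyl azide, DBU, MeCN) would give methyl 2-diazo-2-[4-(tert-butyldimethylsilyloxy)phenyl]acetate F5. Setting out from 6, enantioselective insertion of the carbene from F5 into the phenol O–H bond would follow (Pd(PhCN)2Cl2, chiral spiro-bisoxazoline ligand, NaB[3,5-(CF3)2C6H3]4, 5 Å MS, CHCl3, rt; ligand enantiomer chosen for the R ether). The donor–acceptor carbene should insert into O–H faster than it adds to the trisubstituted prenyl alkene, and the route is rejoined at 9.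

**Further compounds**
F1 | step 8 | (2R,3S,4R)-2-[4-(tert-butyldimethylsilyloxy)phenyl]-5-methoxy-8-(3-methylbut-2-en-1-yl)-7-(triisopropylsilyloxy)chromane-3,4-diol | COc1cc(O[Si](C(C)C)(C(C)C)C(C)C)c(CC=C(C)C)c2c1[C@@H](O)[C@H](O)[C@@H](c1ccc(O[Si](C)(C)C(C)(C)C)cc1)O2
F2 | step 8 | (2R,3S,4S)-2-[4-(tert-butyldimethylsilyloxy)phenyl]-5-methoxy-8-(3-methylbut-2-en-1-yl)-7-(triisopropylsilyloxy)chromane-3,4-diyl phenylboronate (cis-fused dioxaborolane) | COc1cc(O[Si](C(C)C)(C(C)C)C(C)C)c(CC=C(C)C)c2c1[C@@H]1OB(c3ccccc3)O[C@@H]1[C@@H](c1ccc(O[Si](C)(C)C(C)(C)C)cc1)O2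
F3 | step 7 | (R)-2-[4-(tert-butyldimethylsilyloxy)phenyl]-2-[2-(hydroxymethyl)-3-methoxy-6-(3-methylbut-2-en-1-yl)-5-(triisopropylsilyloxy)phenoxy]acetaldehyde (open form of the lactol) | O=C[C@H](Oc1c(CO)c(OC)cc(O[Si](C(C)C)(C(C)C)C(C)C)c1CC=C(C)C)c1ccc(O[Si](C)(C)C(C)(C)C)cc1
F4 | step 5 | methyl 2-[4-(tert-butyldimethylsilyloxy)phenyl]acetate | COC(=O)Cc1ccc(O[Si](C)(C)C(C)(C)C)cc1
F5 | step 5 | methyl 2-diazo-2-[4-(tert-butyldimethylsilyloxy)phenyl]acetate | COC(=O)C(=[N+]=[N-])c1ccc(O[Si](C)(C)C(C)(C)C)cc1
A1 | direct plan | 5-methoxy-2-(3-methylbut-2-en-1-yl)benzene-1,3-diol | COc1cc(O)c(CC=C(C)C)c(O)c1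
A2 | direct plan | (2R,3S)-3-(4-acetoxyphenyl)oxirane-2-carbaldehyde | O=C[C@@H]1O[C@H]1c1ccc(OC(C)=O)cc1
A3 | direct plan | (2R,3S,4S)-2-(4-acetoxyphenyl)-7-hydroxy-5-methoxy-8-(3-methylbut-2-en-1-yl)chromane-3,4-diyl phenylboronate | COc1cc(O)c(CC=C(C)C)c2c1[C@@H]1OB(c3ccccc3)O[C@@H]1[C@@H](c1ccc(OC(C)=O)cc1)O2
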